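The target is an all-trans 1-aryltetralin in which adjacent carbons C2 and C3 of the saturated ring B each carry a hydroxymethyl group: a 2,3-disubstituted butane-1,4-diol, that is, a reduced succinate. The route therefore prepares an open-chain diester in which C2 and C3 are both ester α-carbons, attached to ring A beside a preformed C1 diarylmethine stereocentre, and closes ring B by intramolecular oxidative coupling of its dilithium bis-enolate. This single operation forms the C2–C3 bond, the six-membered ring and both remaining stereocentres under control of C1. The diester comes from a coumarin by rhodium-catalysed asymmetric arylation; ester reduction and hydrogenolysis complete the synthesis.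

Key step: step 8

Remarks. Tetralin numbering is used throughout: C1 carries the aryl group, C2 and C3 the hydroxymethyl groups, C4 is the benzylic CH2, C4a and C8a are the fusion carbons, ring A is the oxygenated benzo ring (C5 H, C6 OMe, C7 OH, C8 OH). The target is (1S,2R,3R), with the C1 aryl, the C2 and the C3 substituents mutually trans. Assumption: (S)-SEGPHOS is assigned to the 4S dihydrocoumarin by analogy with the arylation of simple coumarins; the other ligand enantiomer would be used if the sense proved opposite.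

Step 1
Reactants: 1 3,4-dihydroxy-5-methoxybenzaldehyde (5-hydroxyvanillin); 2 benzyl bromide
Product: 3 4-(benzyloxy)-3-hydroxy-5-methoxybenzaldehyde
Conditions: BnBr (1.05 equiv), NaHCO3, NaI (cat.), DMF, 40 °C
Reagents that add atoms: benzyl bromide, BrCc1ccccc1
Why: The 4-hydroxyl, para to the formyl group, is the more acidic phenol, so the weak base ionises it selectively and Williamson O-benzylation should leave the 3-hydroxyl free.

Step 2
Reactants: 3 4-(benzyloxy)-3-hydroxy-5-methoxybenzaldehyde; 4 methyl (triphenylphosphoranylidene)acetate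
Product: 5 methyl (2E)-3-[4-(benzyloxy)-3-hydroxy-5-methoxyphenyl]prop-2-enoate
Conditions: toluene, 80 °C
Reagents that add atoms: methyl (triphenylphosphoranylidene)acetate, COC(=O)C=P(c1ccccc1)(c1ccccc1)c1ccccc1
Why: Wittig olefination with a stabilised ylide should give the E-cinnamate and tolerates the free phenol.

Step 3
Reactants: 5 methyl (2E)-3-[4-(benzyloxy)-3-hydroxy-5-methoxyphenyl]prop-2-enoate
Product: 6 methyl 3-[4-(benzyloxy)-3-hydroxy-5-methoxyphenyl]propanoate
Conditions: H2 (1 atm), Pd/C, Ph2S (cat.), EtOAc, rt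
Reagents that add atoms: none
Why: Catalytic hydrogenation on sulfide-poisoned Pd/C should saturate the conjugated alkene while the poison suppresses hydrogenolysis of the aryl benzyl ether.

Step 4
Reactants: 6 methyl 3-[4-(benzyloxy)-3-hydroxy-5-methoxyphenyl]propanoate; 7 paraformaldehyde
Product: 9 methyl 3-[4-(benzyloxy)-2-formyl-3-hydroxy-5-methoxyphenyl]propanoate, via ortho-hydroxymethylphenol 8 (not isolated)
Conditions: MgCl2, Et3N, (CH2O)n, MeCN, reflux; aq. HCl work-up
Reagents that add atoms: paraformaldehyde (formaldehyde), C=O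
Why: Magnesium-mediated ortho-formylation of phenols (Casnati–Skattebøl reaction) is ortho-specific through the magnesium phenoxide–formaldehyde chelate, the only free ortho position lies between the hydroxyl and the side chain, and a second formaldehyde oxidises the hydroxymethyl intermediate by hydride transfer.

Step 5
Reactants: 9 methyl 3-[4-(benzyloxy)-2-formyl-3-hydroxy-5-methoxyphenyl]propanoate; 4 methyl (triphenylphosphoranylidene)acetate
Product: 11 methyl 3-[8-(benzyloxy)-7-methoxy-2-oxo-2H-chromen-5-yl]propanoate, via ortho-hydroxycinnamate 10 (not isolated)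
Conditions: PhNEt2, reflux
Reagents that add atoms: methyl (triphenylphosphoranylidene)acetate, COC(=O)C=P(c1ccccc1)(c1ccccc1)c1ccccc1
Why: Wittig olefination of a salicylaldehyde followed by thermal E/Z isomerisation and lactonisation of the ortho-hydroxycinnamate is the standard one-pot coumarin synthesis.

Step 6
Reactants: 11 methyl 3-[8-(benzyloxy)-7-methoxy-2-oxo-2H-chromen-5-yl]propanoate; 12 [4-(benzyloxy)-3-methoxyphenyl]boronic acid
Product: 13 methyl 3-{(4S)-8-(benzyloxy)-4-[4-(benzyloxy)-3-methoxyphenyl]-7-methoxy-2-oxo-3,4-dihydro-2H-chromen-5-yl}propanoate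
Conditions: Rh(acac)(C2H4)2 (3 mol %), (S)-SEGPHOS, ArB(OH)2 (excess), dioxane–H2O 10:1, 60 °C
Reagents that add atoms: [4-(benzyloxy)-3-methoxyphenyl]boronic acid, COc1cc(B(O)O)ccc1OCc1ccccc1
Why: In this rhodium-catalysed asymmetric 1,4-addition of an arylboronic acid (Hayashi–Miyaura reaction) the aryl–rhodium–bisphosphine species inserts the coumarin C3=C4 bond on one enantioface, which sets the future C1 stereocentre, and water releases the lactone from the rhodium enolate.

Step 7
Reactants: 13 methyl 3-{(4S)-8-(benzyloxy)-4-[4-(benzyloxy)-3-methoxyphenyl]-7-methoxy-2-oxo-3,4-dihydro-2H-chromen-5-yl}propanoate; 14 sodium methoxide; 2 benzyl bromide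
Product: 16 methyl (3S)-3-[2,3-bis(benzyloxy)-4-methoxy-6-(3-methoxy-3-oxopropyl)phenyl]-3-[4-(benzyloxy)-3-methoxyphenyl]propanoate, via sodium phenoxide 15 (not isolated)
Conditions: NaOMe (1.1 equiv), MeOH–THF, 0 °C; concentrate; BnBr, DMF, rt
Reagents that add atoms: sodium methoxide, C[O-].[Na+]; benzyl bromide, BrCc1ccccc1
Why: Methoxide opens the aryl lactone by transesterification to the methyl ester and the phenoxide, which Williamson benzylation traps before it can relactonise, and the non-acidic stereocentre is untouched.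

Step 8
Reactants: 16 methyl (3S)-3-[2,3-bis(benzyloxy)-4-methoxy-6-(3-methoxy-3-oxopropyl)phenyl]-3-[4-(benzyloxy)-3-methoxyphenyl]propanoate
Product: 18 dimethyl (1S,2R,3R)-7,8-bis(benzyloxy)-1-[4-(benzyloxy)-3-methoxyphenyl]-6-methoxy-1,2,3,4-tetrahydronaphthalene-2,3-dicarboxylate, via dilithium bis-enolate 17 (not isolated)
Conditions: 16 added to LiN(iPr)2 (2.3 equiv), THF, −78 °C; then CuCl2 (2.5 equiv), DMF, high dilution, −78 to 0 °C
Reagents that add atoms: none
Why: Two equivalents of LiN(iPr)2 convert both ester α-carbons of 16 into the dilithium bis-enolate 17; divalent copper then removes one electron from one enolate to give an electrophilic α-ester radical, which adds to the carbon of the second enolate, and a second electron transfer turns the resulting radical anion into the succinate 18. The closest known reaction type is the oxidative coupling of ester and imide enolates with CuCl2 or iodine, in its intermolecular form the classical route to 2,3-dibenzylsuccinate lignans and in its intramolecular form a route to trans-cycloalkane-1,2-dicarboxylates. Ring B closes in a 6-exo-trig mode, the attacked enolate double bond at C3 lying outside the forming ring. C3 is set relative to C2 in the transition state itself, where the two ester groups take up an anti, pseudo-diequatorial arrangement on the half-chair and so give the 2,3-trans diester. C2 is set relative to the existing C1 stereocentre, the C2 ester turning away from the C1 aryl group with C1–H near the enolate plane to minimise allylic 1,3-strain, so that the 1,2-trans relationship and hence the all-trans 1S,2R,3R isomer should result. The step needs oxidation of the enolates in the presence of three electron-rich arenes, secured by the far lower oxidation potential of lithium enolates, and ring closure in preference to intermolecular coupling or Dieckmann condensation, secured by complete double deprotonation at −78 °C before the oxidant is added and by high dilution.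

Step 9
Reactants: 18 dimethyl (1S,2R,3R)-7,8-bis(benzyloxy)-1-[4-(benzyloxy)-3-methoxyphenyl]-6-methoxy-1,2,3,4-tetrahydronaphthalene-2,3-dicarboxylate
Product: 19 {(1S,2R,3R)-7,8-bis(benzyloxy)-1-[4-(benzyloxy)-3-methoxyphenyl]-6-methoxy-1,2,3,4-tetrahydronaphthalene-2,3-diyl}dimethanol
Conditions: LiAlH4, THF, 0 °C to rt; Fieser work-up
Reagents that add atoms: none
Why: Hydride reduction of both methyl esters should give the 1,4-diol and end the epimerisability of C2 and C3, with the benzyl ethers inert.

Step 10
Reactants: 19 {(1S,2R,3R)-7,8-bis(benzyloxy)-1-[4-(benzyloxy)-3-methoxyphenyl]-6-methoxy-1,2,3,4-tetrahydronaphthalene-2,3-diyl}dimethanol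
Product: 20 (6R,7R,8S)-8-(4-hydroxy-3-methoxyphenyl)-6,7-bis(hydroxymethyl)-3-methoxy-5,6,7,8-tetrahydronaphthalene-1,2-diol (target, 1S,2R,3R in tetralin numbering)
Conditions: H2 (1 atm), Pd/C, MeOH–EtOAc, rt, degassed solvents
Reagents that add atoms: none
Why: Hydrogenolysis of the three aryl benzyl ethers on Pd/C should free the catechol and the guaiacyl phenol without touching any stereocentre or C–C bond.

Compound list
1 | 3,4-dihydroxy-5-methoxybenzaldehyde (5-hydroxyvanillin) | COc1cc(C=O)cc(O)c1O | starting material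
2 | benzyl bromide | BrCc1ccccc1 | starting material
3 | 4-(benzyloxy)-3-hydroxy-5-methoxybenzaldehyde | COc1cc(C=O)cc(O)c1OCc1ccccc1 | intermediate
4 | methyl (triphenylphosphoranylidene)acetate | COC(=O)C=P(c1ccccc1)(c1ccccc1)c1ccccc1 | starting material
5 | methyl (2E)-3-[4-(benzyloxy)-3-hydroxy-5-methoxyphenyl]prop-2-enoate | COC(=O)/C=C/c1cc(O)c(OCc2ccccc2)c(OC)c1 | intermediate
6 | methyl 3-[4-(benzyloxy)-3-hydroxy-5-methoxyphenyl]propanoate | COC(=O)CCc1cc(O)c(OCc2ccccc2)c(OC)c1 | intermediate
7 | paraformaldehyde (source of formaldehyde) | C=O | starting material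
8 | methyl 3-[4-(benzyloxy)-3-hydroxy-2-(hydroxymethyl)-5-methoxyphenyl]propanoate (present in the flask as its magnesium phenoxide) | COC(=O)CCc1cc(OC)c(OCc2ccccc2)c(O)c1CO | intermediate
9 | methyl 3-[4-(benzyloxy)-2-formyl-3-hydroxy-5-methoxyphenyl]propanoate | COC(=O)CCc1cc(OC)c(OCc2ccccc2)c(O)c1C=O | intermediate
10 | methyl (2E)-3-[3-(benzyloxy)-2-hydroxy-4-methoxy-6-(3-methoxy-3-oxopropyl)phenyl]prop-2-enoate | COC(=O)CCc1cc(OC)c(OCc2ccccc2)c(O)c1/C=C/C(=O)OC | intermediate
11 | methyl 3-[8-(benzyloxy)-7-methoxy-2-oxo-2H-chromen-5-yl]propanoate | COC(=O)CCc1cc(OC)c(OCc2ccccc2)c2OC(=O)C=Cc12 | intermediate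
12 | [4-(benzyloxy)-3-methoxyphenyl]boronic acid | COc1cc(B(O)O)ccc1OCc1ccccc1 | starting material
13 | methyl 3-{(4S)-8-(benzyloxy)-4-[4-(benzyloxy)-3-methoxyphenyl]-7-methoxy-2-oxo-3,4-dihydro-2H-chromen-5-yl}propanoate | COc1cc([C@@H]2CC(=O)Oc3c(OCc4ccccc4)c(OC)cc(CCC(=O)OC)c32)ccc1OCc1ccccc1 | intermediate
14 | sodium methoxide | C[O-].[Na+] | starting material
15 | sodium 6-(benzyloxy)-2-{(1S)-1-[4-(benzyloxy)-3-methoxyphenyl]-3-methoxy-3-oxopropyl}-5-methoxy-3-(3-methoxy-3-oxopropyl)phenolate | COc1cc([C@H](CC(=O)OC)c2c([O-])c(OCc3ccccc3)c(OC)cc2CCC(=O)OC)ccc1OCc1ccccc1.[Na+] | intermediate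
16 | methyl (3S)-3-[2,3-bis(benzyloxy)-4-methoxy-6-(3-methoxy-3-oxopropyl)phenyl]-3-[4-(benzyloxy)-3-methoxyphenyl]propanoate | COc1cc([C@H](CC(=O)OC)c2c(OCc3ccccc3)c(OCc3ccccc3)c(OC)cc2CCC(=O)OC)ccc1OCc1ccccc1 | intermediate
17 | dilithium bis-enolate of 16 (S at the diarylmethine; both ester enolates drawn with the α-substituent trans to O–Li, as expected from LiN(iPr)2 in THF) | COc1cc([C@H](/C=C(\OC)O[Li])c2c(OCc3ccccc3)c(OCc3ccccc3)c(OC)cc2C/C=C(\OC)O[Li])ccc1OCc1ccccc1 | intermediate
18 | dimethyl (1S,2R,3R)-7,8-bis(benzyloxy)-1-[4-(benzyloxy)-3-methoxyphenyl]-6-methoxy-1,2,3,4-tetrahydronaphthalene-2,3-dicarboxylate | COc1cc([C@H]2c3c(cc(OC)c(OCc4ccccc4)c3OCc3ccccc3)C[C@@H](C(=O)OC)[C@@H]2C(=O)OC)ccc1OCc1ccccc1 | intermediate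
19 | {(1S,2R,3R)-7,8-bis(benzyloxy)-1-[4-(benzyloxy)-3-methoxyphenyl]-6-methoxy-1,2,3,4-tetrahydronaphthalene-2,3-diyl}dimethanol | COc1cc([C@H]2c3c(cc(OC)c(OCc4ccccc4)c3OCc3ccccc3)C[C@@H](CO)[C@@H]2CO)ccc1OCc1ccccc1 | intermediate
20 | (6R,7R,8S)-8-(4-hydroxy-3-methoxyphenyl)-6,7-bis(hydroxymethyl)-3-methoxy-5,6,7,8-tetrahydronaphthalene-1,2-diol | COc1cc([C@H]2c3c(cc(OC)c(O)c3O)C[C@@H](CO)[C@@H]2CO)ccc1O | target

Total step count: 10. Longest linear sequence: 10 steps (1 to 20); compounds 2, 4, 7, 12 and 14 are purchased.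

Steps most likely to fail

Step 8 (key step). The risk is poor facial selectivity at C2 relative to C1, because the peri benzyloxy group at C8 can push the C1 aryl group pseudo-axial and change the preferred half-chair. Intermolecular coupling and Dieckmann condensation of a mono-enolate are further risks. The fallback keeps the same ring closure but places both new centres under auxiliary control. It sets out from 16: saponification (LiOH, THF–H2O) should give the diacid F1, and DCC/DMAP acylation of two equivalents of (4S)-4-benzyl-1,3-oxazolidin-2-one should give the bis-imide F2. LiN(iPr)2 in THF at −78 °C should form the chelated dilithium bis-(Z)-enolate F3, and CuCl2 should oxidise it to the cyclised bis-imide F4. Each enolate is expected to bond on the face away from its benzyl group, the sense known from Evans alkylations and from intramolecular couplings of such bis-imides, which corresponds to 2R,3R. Reductive removal of both auxiliaries with LiBH4 (THF–H2O) would return to the route at 19.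

Step 6. The risk is slow insertion of the C3=C4 bond into the aryl–rhodium bond, caused by the peri side chain at C5 of the coumarin, so that protodeboronation of 12 outruns the addition or the enantioselectivity erodes. The fallback installs the aryl group without a stereocentre and sets the stereocentre with hydride. It sets out from 11: oxidative Heck arylation with 12 (Pd(OAc)2, 1,10-phenanthroline, O2, DMF, 80 °C) should give the 4-arylcoumarin F5. Asymmetric conjugate reduction with copper hydride (Cu(OAc)2, DTBM-SEGPHOS in the enantiomer that gives 4S, diethoxymethylsilane, t-BuOH, toluene) should set the stereocentre, with expected further reduction of the aryl lactone to the lactol F6. Fétizon oxidation (Ag2CO3 on Celite, toluene, reflux) would return to the route at 13.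

Step 4. The risk is sluggish or incomplete formylation at the ortho carbon flanked by the hydroxyl and the propanoate chain, with formaldehyde oligomer formation taking over. The fallback reaches the coumarin by an intramolecular arylation. It sets out from 6: esterification with propiolic acid (DCC, DMAP cat., CH2Cl2, 0 °C) should give the aryl propiolate F7. Gold-catalysed intramolecular hydroarylation ((Ph3P)AuCl, AgSbF6, 1,2-dichloroethane, rt) at the only free ortho position would return to the route at 11, bypassing 9 and 10.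

Further compounds
F1 | step 8 | (3S)-3-[2,3-bis(benzyloxy)-6-(2-carboxyethyl)-4-methoxyphenyl]-3-[4-(benzyloxy)-3-methoxyphenyl]propanoic acid | COc1cc([C@H](CC(=O)O)c2c(OCc3ccccc3)c(OCc3ccccc3)c(OC)cc2CCC(=O)O)ccc1OCc1ccccc1
F2 | step 8 | bis-imide of F1 with two (4S)-4-benzyl-2-oxo-1,3-oxazolidin-3-yl groups | COc1cc([C@H](CC(=O)N2C(=O)OC[C@@H]2Cc2ccccc2)c2c(OCc3ccccc3)c(OCc3ccccc3)c(OC)cc2CCC(=O)N2C(=O)OC[C@@H]2Cc2ccccc2)ccc1OCc1ccccc1
F3 | step 8 | dilithium bis-(Z)-enolate of F2 | COc1cc([C@H](/C=C(\O[Li])N2C(=O)OC[C@@H]2Cc2ccccc2)c2c(OCc3ccccc3)c(OCc3ccccc3)c(OC)cc2C/C=C(\O[Li])N2C(=O)OC[C@@H]2Cc2ccccc2)ccc1OCc1ccccc1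
F4 | step 8 | (1S,2R,3R)-7,8-bis(benzyloxy)-1-[4-(benzyloxy)-3-methoxyphenyl]-6-methoxy-1,2,3,4-tetrahydronaphthalene-2,3-dicarbonyl bis[(4S)-4-benzyl-1,3-oxazolidin-2-one] imide | COc1cc([C@H]2c3c(cc(OC)c(OCc4ccccc4)c3OCc3ccccc3)C[C@@H](C(=O)N3C(=O)OC[C@@H]3Cc3ccccc3)[C@@H]2C(=O)N2C(=O)OC[C@@H]2Cc2ccccc2)ccc1OCc1ccccc1
F5 | step 6 | methyl 3-{8-(benzyloxy)-4-[4-(benzyloxy)-3-methoxyphenyl]-7-methoxy-2-oxo-2H-chromen-5-yl}propanoate | COc1cc(C2=CC(=O)Oc3c(OCc4ccccc4)c(OC)cc(CCC(=O)OC)c32)ccc1OCc1ccccc1
F6 | step 6 | methyl 3-{(4S)-8-(benzyloxy)-4-[4-(benzyloxy)-3-methoxyphenyl]-2-hydroxy-7-methoxy-3,4-dihydro-2H-chromen-5-yl}propanoate (lactol, both configurations at the hemiacetal carbon) | COc1cc([C@@H]2CC(O)Oc3c(OCc4ccccc4)c(OC)cc(CCC(=O)OC)c32)ccc1OCc1ccccc1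
F7 | step 4 | 2-(benzyloxy)-3-methoxy-5-(3-methoxy-3-oxopropyl)phenyl prop-2-ynoate | COC(=O)CCc1cc(OC(=O)C#C)c(OCc2ccccc2)c(OC)c1
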